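**Plan**

1. Retrosynthesis: the benzyl ethers come off last. C3 and C3' are traced back to their 2,3-trans epimers. Both aryl-ketone bonds C4–C3 and C4'–C3' are then cut together, which opens both pyranone rings to an alkyne-linked bis(salicylaldehyde ether). The two aryl–O1 bonds (SNAr) and the alkyne–C2' bond (alkynylation) are cut last.
2. Enabling feature: C4(=O)–C3–C3'–C4'(=O) is a 1,4-diketone. Each carbonyl sits on a benzo ring whose ortho oxygen (O1, O1') is bonded to C2 (C2'). C3–C3' is therefore a doubly hydroacylated alkyne, and each formyl C–H reaches its alkyne carbon through a six-membered ring.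
3. Forward: anisaldehyde and silylacetylene give the first carbinol; SNAr, a second alkynylation and a second SNAr give the bis-nitrile; DIBAL gives the dialdehyde. One carbene-catalysed pot then closes the pyranone ring of unit A (hydroacylation, C4–C3) and the pyranone ring of unit B (Stetter, C4'–C3').
4. Stereochemistry: C2 and C2' come from two catalyst-controlled zinc alkynylations and are retained in the SNAr steps. C3 and C3' come from kinetic protonation of the dienediolate anti to the 2-aryl groups, which gives 2,3-cis in both halves.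

Key step: step 10

Remarks on the chemistry: unprimed locants are unit A (5,7-dioxygenated half) and primed locants are unit B (7'-methoxy half). The sense of induction of the zinc alkynylation is assumed to follow the ligand enantiomer; the enantiomer that delivers the (S)-carbinols 8 and 11 is used in steps 4 and 7.

**Route**

Step 1
Reactants: 1 2,6-difluoro-4-hydroxybenzonitrile
Product: 2 4-(benzyloxy)-2,6-difluorobenzonitrile
Conditions: BnBr, K2CO3, DMF, rt
Reagents that add atoms: benzyl bromide, BrCc1ccccc1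
Why: Williamson O-alkylation of the acidic phenol should proceed cleanly, since the phenoxide is far more nucleophilic towards benzyl bromide than towards the fluoroarene.

Step 2
Reactants: 2 4-(benzyloxy)-2,6-difluorobenzonitrile
Product: 3 2,4-bis(benzyloxy)-6-fluorobenzonitrile
Conditions: BnOH (1.05 equiv), NaH (1.05 equiv), THF, 0 °C to rt
Reagents that add atoms: benzyl alcohol, OCc1ccccc1
Why: SNAr at a C–F bond ortho to the nitrile should stop after one substitution, because the two fluorines are equivalent and the first alkoxy group makes the ring less electrophilic.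

Step 3
Reactants: 4 2,6-difluoro-4-methoxybenzonitrile
Product: 5 2-(benzyloxy)-6-fluoro-4-methoxybenzonitrile
Conditions: BnOH (1.05 equiv), NaH (1.05 equiv), THF, 0 °C to rt
Reagents that add atoms: benzyl alcohol, OCc1ccccc1
Why: The same mono-SNAr as in step 2 should give the fluoroarene for unit B with the 7'-methoxy group already in place.

Step 4
Reactants: 6 4-methoxybenzaldehyde; 7 ethynyltrimethylsilane
Product: 8 (S)-1-(4-methoxyphenyl)-3-(trimethylsilyl)prop-2-yn-1-ol
Conditions: 7 (2.8 equiv), Me2Zn (2.9 equiv), ProPhenol ligand 2,6-bis{[2-(hydroxydiphenylmethyl)pyrrolidin-1-yl]methyl}-4-methylphenol (enantiomer giving the (S)-carbinol, 10 mol%), Ph3P=O (20 mol%), toluene, 0 °C; then H2O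
Reagents that add atoms: none
Why: Catalytic asymmetric zinc alkynylation of an aryl aldehyde, in which the dinuclear zinc–ligand complex selects the aldehyde face and so sets the future C2.

Step 5
Reactants: 8 (S)-1-(4-methoxyphenyl)-3-(trimethylsilyl)prop-2-yn-1-ol
Product: 9 (R)-1-(4-methoxyphenyl)prop-2-yn-1-ol
Conditions: K2CO3 (0.2 equiv), MeOH, rt
Reagents that add atoms: none
Why: Methanolysis of the alkynyl–silicon bond (protodesilylation) leaves the carbinol centre untouched; the descriptor changes only because the ethynyl group now ranks below the aryl group.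

Step 6
Reactants: 9 (R)-1-(4-methoxyphenyl)prop-2-yn-1-ol; 3 2,4-bis(benzyloxy)-6-fluorobenzonitrile
Product: 10 2,4-bis(benzyloxy)-6-{[(1R)-1-(4-methoxyphenyl)prop-2-yn-1-yl]oxy}benzonitrile
Conditions: NaH (1.05 equiv), DMF, 0 °C; then 3, 0 °C to rt
Reagents that add atoms: none
Why: SNAr of the propargylic alkoxide at the C–F bond ortho to the nitrile forms the aryl–O1 bond at the arene, so the carbinol C–O bond is not broken and its configuration is retained.

Step 7
Reactants: 10 2,4-bis(benzyloxy)-6-{[(1R)-1-(4-methoxyphenyl)prop-2-yn-1-yl]oxy}benzonitrile; 6 4-methoxybenzaldehyde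
Product: 11 2,4-bis(benzyloxy)-6-{[(1S,4S)-4-hydroxy-1,4-bis(4-methoxyphenyl)but-2-yn-1-yl]oxy}benzonitrile
Conditions: Me2Zn (2.0 equiv), same ProPhenol ligand enantiomer as in step 4 (20 mol%), Ph3P=O (40 mol%), toluene, 0 °C; 6 (1.5 equiv), 0 °C to rt; then H2O
Reagents that add atoms: none
Why: A second catalytic asymmetric zinc alkynylation, tolerated by the nitrile, sets the future C2' under catalyst control; the remote first centre should exert no bias, and any minor enantiomer of 10 ends up mainly in a separable diastereomer.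

Step 8
Reactants: 11 2,4-bis(benzyloxy)-6-{[(1S,4S)-4-hydroxy-1,4-bis(4-methoxyphenyl)but-2-yn-1-yl]oxy}benzonitrile; 5 2-(benzyloxy)-6-fluoro-4-methoxybenzonitrile
Product: 12 2,4-bis(benzyloxy)-6-{[(1S,4S)-4-[3-(benzyloxy)-2-cyano-5-methoxyphenoxy]-1,4-bis(4-methoxyphenyl)but-2-yn-1-yl]oxy}benzonitrile
Conditions: NaH (1.05 equiv), DMF, 0 °C; then 5, 0 °C to rt
Reagents that add atoms: none
Why: A second SNAr at the C–F bond ortho to a nitrile forms the aryl–O1' bond with retention at the carbinol carbon, as in step 6.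

Step 9
Reactants: 12 2,4-bis(benzyloxy)-6-{[(1S,4S)-4-[3-(benzyloxy)-2-cyano-5-methoxyphenoxy]-1,4-bis(4-methoxyphenyl)but-2-yn-1-yl]oxy}benzonitrile
Product: 14 2,4-bis(benzyloxy)-6-{[(1S,4S)-4-[3-(benzyloxy)-2-formyl-5-methoxyphenoxy]-1,4-bis(4-methoxyphenyl)but-2-yn-1-yl]oxy}benzaldehyde, via bis-aldimine 13 (not isolated)
Conditions: i-Bu2AlH (2.6 equiv), CH2Cl2, −78 °C to −40 °C; then wet silica gel/H2O, rt
Reagents that add atoms: water, O
Why: Partial reduction of both aryl nitriles by DIBAL stops at the N-aluminated aldimines, which hydrolyse on work-up to the dialdehyde; the internal alkyne and the ethers are inert at low temperature.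

Step 10
Reactants: 14 2,4-bis(benzyloxy)-6-{[(1S,4S)-4-[3-(benzyloxy)-2-formyl-5-methoxyphenoxy]-1,4-bis(4-methoxyphenyl)but-2-yn-1-yl]oxy}benzaldehyde
Product: 16 (2R,2'R,3S,3'S)-5,5',7-tris(benzyloxy)-7'-methoxy-2,2'-bis(4-methoxyphenyl)-[3,3'-bichromane]-4,4'-dione, via ylidene chromanone 15 (not isolated)
Conditions: 3-(2,4,6-trimethylphenyl)-4,5-dimethylthiazol-3-ium perchlorate (20 mol%), K2CO3 (40 mol%), THF, 70 °C, dilute
Reagents that add atoms: none
Why: The carbene from the thiazolium salt adds to one formyl group, and the resulting Breslow intermediate transfers its acyl carbon and hydroxyl hydrogen syn across the tethered alkyne (6-exo-dig), which forms C4–C3 and closes the pyranone ring of unit A as the (E)-3-ylidene chromanone 15. The second Breslow intermediate then adds to the beta carbon C3' of this enone (intramolecular Stetter reaction, 6-exo-trig), which forms C4'–C3' and closes the pyranone ring of unit B, and the enolate is protonated at C3. The closest known reactions are the carbene-catalysed hydroacylation of O-propargyl salicylaldehydes to 3-ylidene chromanones and its cascade with a Stetter addition. C3' is set in the C–C bond formation under allylic 1,3-strain (C2'–H in the alkene plane, acyl delivered from the O1' face, hence 2',3'-trans) and C3 by enolate protonation followed by carbonate equilibration to 2,3-trans; neither centre is relied on, because step 11 resets both and any C3/C3' epimers are carried along. The step needs hydroacylation to beat benzoin coupling and six-membered to beat seven-membered closure, which the two ortho oxygens flanking each formyl group and the O1–C2 tether length should secure, while the weak carbonate base spares the C2–H bonds; the order in which the two formyl groups react is immaterial because both orders converge on 16.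

Step 11
Reactants: 16 (2R,2'R,3S,3'S)-5,5',7-tris(benzyloxy)-7'-methoxy-2,2'-bis(4-methoxyphenyl)-[3,3'-bichromane]-4,4'-dione
Product: 18 (2R,2'R,3R,3'R)-5,5',7-tris(benzyloxy)-7'-methoxy-2,2'-bis(4-methoxyphenyl)-[3,3'-bichromane]-4,4'-dione, via dilithium bis-enolate 17 (not isolated)
Conditions: LDA (3.0 equiv), THF, −78 °C to −40 °C; then AcOH (excess) in THF, −78 °C
Reagents that add atoms: none
Why: Double enolisation followed by kinetic protonation of the enolates: in 17 each 2-aryl group should sit pseudoaxial on its 2H-chromene ring to avoid allylic strain with the C3 substituent, so the proton enters C3 and C3' anti to the aryl group and gives the 2,3-cis arrangement in both halves, that is (3R,3'R) from (2R,2'R).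

Step 12
Reactants: 18 (2R,2'R,3R,3'R)-5,5',7-tris(benzyloxy)-7'-methoxy-2,2'-bis(4-methoxyphenyl)-[3,3'-bichromane]-4,4'-dione
Product: 19 (2R,2'R,3R,3'R)-5,5',7-trihydroxy-7'-methoxy-2,2'-bis(4-methoxyphenyl)-[3,3'-bichromane]-4,4'-dione
Conditions: H2 (1 atm), Pd/C (10 wt%), EtOAc, rt
Reagents that add atoms: none
Why: Neutral hydrogenolysis of the three primary aryl benzyl ethers should be much faster than cleavage of the hindered cyclic C2–O1 ethers and does not enolise the ketones, so the cis centres survive.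

**Compound list**

1 | 2,6-difluoro-4-hydroxybenzonitrile | N#Cc1c(F)cc(O)cc1F | starting material
2 | 4-(benzyloxy)-2,6-difluorobenzonitrile | N#Cc1c(F)cc(OCc2ccccc2)cc1F | intermediate
3 | 2,4-bis(benzyloxy)-6-fluorobenzonitrile | N#Cc1c(F)cc(OCc2ccccc2)cc1OCc1ccccc1 | intermediate
4 | 2,6-difluoro-4-methoxybenzonitrile | COc1cc(F)c(C#N)c(F)c1 | starting material
5 | 2-(benzyloxy)-6-fluoro-4-methoxybenzonitrile | COc1cc(F)c(C#N)c(OCc2ccccc2)c1 | intermediate
6 | 4-methoxybenzaldehyde | COc1ccc(C=O)cc1 | starting material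
7 | ethynyltrimethylsilane | C#C[Si](C)(C)C | starting material
8 | (S)-1-(4-methoxyphenyl)-3-(trimethylsilyl)prop-2-yn-1-ol | COc1ccc([C@@H](C#C[Si](C)(C)C)O)cc1 | intermediate
9 | (R)-1-(4-methoxyphenyl)prop-2-yn-1-ol | COc1ccc([C@@H](C#C)O)cc1 | intermediate
10 | 2,4-bis(benzyloxy)-6-{[(1R)-1-(4-methoxyphenyl)prop-2-yn-1-yl]oxy}benzonitrile | COc1ccc([C@@H](C#C)Oc2cc(OCc3ccccc3)cc(OCc3ccccc3)c2C#N)cc1 | intermediate
11 | 2,4-bis(benzyloxy)-6-{[(1S,4S)-4-hydroxy-1,4-bis(4-methoxyphenyl)but-2-yn-1-yl]oxy}benzonitrile | COc1ccc([C@@H](C#C[C@@H](O)c2ccc(OC)cc2)Oc2cc(OCc3ccccc3)cc(OCc3ccccc3)c2C#N)cc1 | intermediate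
12 | 2,4-bis(benzyloxy)-6-{[(1S,4S)-4-[3-(benzyloxy)-2-cyano-5-methoxyphenoxy]-1,4-bis(4-methoxyphenyl)but-2-yn-1-yl]oxy}benzonitrile | COc1ccc([C@@H](C#C[C@@H](Oc2cc(OC)cc(OCc3ccccc3)c2C#N)c2ccc(OC)cc2)Oc2cc(OCc3ccccc3)cc(OCc3ccccc3)c2C#N)cc1 | intermediate
13 | bis-aldimine of 14 (both formyl groups as CH=NH, (1S,4S)) | COc1ccc([C@@H](C#C[C@@H](Oc2cc(OC)cc(OCc3ccccc3)c2C=N)c2ccc(OC)cc2)Oc2cc(OCc3ccccc3)cc(OCc3ccccc3)c2C=N)cc1 | intermediate (not isolated)
14 | 2,4-bis(benzyloxy)-6-{[(1S,4S)-4-[3-(benzyloxy)-2-formyl-5-methoxyphenoxy]-1,4-bis(4-methoxyphenyl)but-2-yn-1-yl]oxy}benzaldehyde | COc1ccc([C@@H](C#C[C@@H](Oc2cc(OC)cc(OCc3ccccc3)c2C=O)c2ccc(OC)cc2)Oc2cc(OCc3ccccc3)cc(OCc3ccccc3)c2C=O)cc1 | intermediate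
15 | 2-(benzyloxy)-6-{[(1R)-2-[(2S,3E)-5,7-bis(benzyloxy)-2-(4-methoxyphenyl)-4-oxochroman-3-ylidene]-1-(4-methoxyphenyl)ethyl]oxy}-4-methoxybenzaldehyde | COc1ccc([C@@H]2Oc3cc(OCc4ccccc4)cc(OCc4ccccc4)c3C(=O)/C2=C/[C@@H](Oc2cc(OC)cc(OCc3ccccc3)c2C=O)c2ccc(OC)cc2)cc1 | intermediate (not isolated)
16 | (2R,2'R,3S,3'S)-5,5',7-tris(benzyloxy)-7'-methoxy-2,2'-bis(4-methoxyphenyl)-[3,3'-bichromane]-4,4'-dione (2,3-trans in both halves) | COc1ccc([C@@H]2Oc3cc(OCc4ccccc4)cc(OCc4ccccc4)c3C(=O)[C@H]2[C@@H]2C(=O)c3c(OCc4ccccc4)cc(OC)cc3O[C@H]2c2ccc(OC)cc2)cc1 | intermediate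
17 | dilithium (2S,2'S)-5,5',7-tris(benzyloxy)-7'-methoxy-2,2'-bis(4-methoxyphenyl)-2H,2'H-[3,3'-bichromene]-4,4'-bis(olate) | COc1ccc([C@@H]2Oc3cc(OCc4ccccc4)cc(OCc4ccccc4)c3C([O-])=C2C2=C([O-])c3c(OCc4ccccc4)cc(OC)cc3O[C@H]2c2ccc(OC)cc2)cc1.[Li+].[Li+] | intermediate (not isolated)
18 | (2R,2'R,3R,3'R)-5,5',7-tris(benzyloxy)-7'-methoxy-2,2'-bis(4-methoxyphenyl)-[3,3'-bichromane]-4,4'-dione (2,3-cis in both halves) | COc1ccc([C@@H]2Oc3cc(OCc4ccccc4)cc(OCc4ccccc4)c3C(=O)[C@@H]2[C@H]2C(=O)c3c(OCc4ccccc4)cc(OC)cc3O[C@H]2c2ccc(OC)cc2)cc1 | intermediate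
19 | (2R,2'R,3R,3'R)-5,5',7-trihydroxy-7'-methoxy-2,2'-bis(4-methoxyphenyl)-[3,3'-bichromane]-4,4'-dione | COc1ccc([C@@H]2Oc3cc(O)cc(O)c3C(=O)[C@@H]2[C@H]2C(=O)c3c(O)cc(OC)cc3O[C@H]2c2ccc(OC)cc2)cc1 | target

**Totals**

Total step count: 12.
Longest linear sequence: 9 steps (6 to 19 through steps 4 to 12; the branch from 1 through steps 1, 2 and 6 to 12 is equally long).

**Steps most likely to fail**

1. Step 10. Carbene addition to the two di-ortho-oxygenated, electron-rich formyl groups may be slow. The intermediate ylidene chromanone may isomerise under base to the 3-alkylflavone, with loss of the C2 centre, before the second ring closes. The sequence may also stall after the first cyclisation. Fallback by acyl radical cyclisation, setting out from 14 and returning at 16: Pinnick oxidation (NaClO2, NaH2PO4, 2-methyl-2-butene, t-BuOH/H2O) should give the dicarboxylic acid F1. Treatment with (PhSe)2 and PBu3 should give the bis(Se-phenyl selenoester) F2. Slow addition of Bu3SnH with AIBN in benzene at 80 °C should generate the first acyl radical, which closes 6-exo-dig onto the alkyne; after reduction of the vinyl radical, the second acyl radical closes 6-exo-trig onto the enone and gives 16 as a C3/C3' mixture, which step 11 accepts.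

2. Step 11. Deprotonation at the two hindered tertiary alpha carbons may be incomplete. The enolates may open by E1cB loss of the ring phenoxide. Facial selectivity in the two protonations may be insufficient. Fallback through the furan and the enedione, setting out from 16 and returning at 18: Paal–Knorr dehydration (TsOH·H2O cat., toluene, 80 °C) should give the bis(chromeno)-fused 2,5-diarylfuran F3, with both C2 centres intact. Oxidative ring opening with mCPBA in CH2Cl2 at 0 °C should give the (Z)-enedione F4. Reduction with Zn dust in AcOH at rt should pass through the bis-enol, whose ketonisation anti to the 2-aryl groups gives 18.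

3. Step 8 (the same concern applies, less severely, to step 6). The hindered secondary alkoxide may attack the alkoxy-substituted fluoroarene sluggishly. Base-induced propargyl–allenyl isomerisation or epimerisation at the existing propargylic centre may compete. Fallback that forms the ether at the carbinol carbon instead of at the arene, setting out from 10 and 5 and returning at 12: step 7 is run with the enantiomeric ligand to give the epimeric carbinol F5. Compound 5 is converted with KOH in DMSO at 80 °C into the phenol F6. Mitsunobu coupling of F5 with F6 (PPh3, DIAD, THF, 0 °C) should give 12 with inversion at the carbinol carbon.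

**Further compounds**

F1 | step 10 | 2,4-bis(benzyloxy)-6-{[(1S,4S)-4-[3-(benzyloxy)-2-carboxy-5-methoxyphenoxy]-1,4-bis(4-methoxyphenyl)but-2-yn-1-yl]oxy}benzoic acid | COc1ccc([C@@H](C#C[C@@H](Oc2cc(OC)cc(OCc3ccccc3)c2C(=O)O)c2ccc(OC)cc2)Oc2cc(OCc3ccccc3)cc(OCc3ccccc3)c2C(=O)O)cc1
F2 | step 10 | bis(Se-phenyl selenoester) of F1 | COc1ccc([C@@H](C#C[C@@H](Oc2cc(OC)cc(OCc3ccccc3)c2C(=O)[Se]c2ccccc2)c2ccc(OC)cc2)Oc2cc(OCc3ccccc3)cc(OCc3ccccc3)c2C(=O)[Se]c2ccccc2)cc1
F3 | step 11 | (S,S)-bis(chromeno)-fused 2,5-diarylfuran (furan C3 and C4 are the former C3 and C3'; furan oxygen bridges C4 and C4') | COc1ccc([C@@H]2Oc3cc(OCc4ccccc4)cc(OCc4ccccc4)c3-c3oc4c(c32)[C@H](c2ccc(OC)cc2)Oc2cc(OC)cc(OCc5ccccc5)c2-4)cc1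
F4 | step 11 | (2S,2'S,Z)-5,5',7-tris(benzyloxy)-7'-methoxy-2,2'-bis(4-methoxyphenyl)-[3,3'-bichromanylidene]-4,4'-dione | COc1ccc([C@@H]2Oc3cc(OCc4ccccc4)cc(OCc4ccccc4)c3C(=O)/C2=C2\C(=O)c3c(OCc4ccccc4)cc(OC)cc3O[C@H]2c2ccc(OC)cc2)cc1
F5 | step 8 | 2,4-bis(benzyloxy)-6-{[(1S,4R)-4-hydroxy-1,4-bis(4-methoxyphenyl)but-2-yn-1-yl]oxy}benzonitrile | COc1ccc([C@@H](C#C[C@H](O)c2ccc(OC)cc2)Oc2cc(OCc3ccccc3)cc(OCc3ccccc3)c2C#N)cc1
F6 | step 8 | 2-(benzyloxy)-6-hydroxy-4-methoxybenzonitrile | COc1cc(O)c(C#N)c(OCc2ccccc2)c1
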